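## The problem

Labels used throughout: ring A is A1 (C–CH3), A2 (C–H), A3 (C–OH), A4 (C–CHO), A5 (C–O, ether), A6 (C–C11, the lactone carbonyl carbon). Ring B is B1 (C–O, ester), B2 (C–CH3), B3 (C–C4, ketone side of the pyranone), B4 (C–O1 of the pyranone), B5 (C–OH), B6 (C–O, ether). The pyranone is O1, C2 (CMe2), C3 (CH2), C4 (C=O).

- The target 17 is a depsidone. Rings A and B are joined by the ester C11(=O)–O(B1) and by the diaryl ether A5–O–B6, which closes a seven-membered dioxepinone. A 2,2-dimethylpyran-4-one is fused across B3/B4.
- There is no stereocentre, and the dioxepinone ring is not expected to give configurationally stable conformers. The compound is therefore treated as achiral, and the whole difficulty is regiochemical.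
- Ring B is hexasubstituted, with four contiguous oxygens in four different roles: ester at B1, ether at B6, free hydroxyl at B5, pyran oxygen at B4.
- O(B1) and O(B5) both flank O(B6), and O(B1) and O(B6) are neighbours. Under base an acyl group or an activated aryl group can therefore migrate between these oxygens, and a lactone could close onto the wrong hydroxyl.
- The diaryl ether carries four ortho substituents.
- Several groups limit the reagents. The aryl ester of the lactone does not tolerate hydroxide or thiolate. The aldehyde can condense with the enolisable C3 methylene under base. The pyranone is a β-aryloxy ketone that can open by β-elimination or by ionisation at C2. A free tetraoxygenated ring B is easily oxidised to a quinone.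
- The enabling feature is that the B1/B4/B5/B6 oxygens and the B2 methyl reproduce the hydroquinone of 2,3-dimethoxy-5-methyl-1,4-benzoquinone. Its only C–H is B3 and the only hydroxyl next to B3 is O(B4). A five-carbon unsaturated acid can therefore be attached in one way only, and the new ketone ends up para to O(B6), which marks that methyl ether for selective removal.

## Retrosynthesis

**17 to 16 (two O–CH3 bonds).** The last cut is at the methyl ethers on O(A3) and O(B5) of the depsidone 16. Both methyls come with the commercial starting materials, so no protecting group is installed for them. The O(A3) methyl keeps ring A free of a phenoxide that would switch off its electrophilicity. The O(B5) methyl ensures that only O(B1) can lactonise. The forward step must cleave two aryl methyl ethers without opening the lactone or the pyranone.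

**16 to 15 to 14 (the ester C11–O(B1)).** The lactone is opened to the hydroxy acid 15, which is generated in the flask from diaryl ether 14 (tert-butyl ester on C11, MOM ether on O(B1)). Closing the ester last, under acid, is preferred to closing the ether last. An ether-last route needs a phenoxide on O(B6) next to an ester on O(B1), and acyl migration between these two oxygens would then decide the product. In 14 one acid removes both masking groups and no base is present at any point after the ether exists. The forward step is a seven-membered lactonisation of a di-ortho-substituted benzoic acid.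

**14 to 7 + 13 (the ether A5–O(B6)).** This cut gives two benzene building blocks of similar size: ring B phenol 7 and ring A fluoride 13. Fluorine on A5 sits between the formyl and ester groups, and the donors (OMe, CH3) are meta to it, so addition–elimination is electronically well set up. O(B1) is masked in 7. Coupling a free B1/B6 catechol instead would rest on an acidity difference and could be undone by a Smiles aryl shift to O(B1). The forward reaction must form a crowded diaryl ether intermolecularly.

**7 to 6 to 5 (O(B6)–CH3, with O(B1) masked).** No skeletal bond is cut. Phenol 7 comes from MOM ether 6 by nucleophilic demethylation of the one methyl ether para to the ketone, and 6 comes from phenol 5. The MOM group is chosen because it survives thiolate and carbonate and leaves under the acid that removes the tert-butyl ester. The forward demethylation must distinguish O(B6)–CH3 (para to C4=O) from O(B5)–CH3 (meta).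

**5 to 2 + 3, and 2 to 1 (B3–C4 and O1–C2).** The pyranone is removed in one cut to hydroquinone 2 and 3-methylbut-2-enoic acid 3, through the uncyclised aryl enone 4. This is preferred to building the pyranone late because on 2 there is only one possible site on carbon and one on oxygen, and no second aromatic ring competes. Hydroquinone 2 is one reduction from commercial quinone 1. The forward step must favour acylation at B3 over conjugate alkylation and leave O(B1)H free.

**13 to 12 to 11 to 10 to 8 (ring A carbons at A4 and A6).** The tert-butyl ester 13 comes from acid 12, made by carbonylation of bromide 11. Bromide 11 comes from aldehyde 10 by bromination para to the methoxy group, and 10 from 1-fluoro-3-methoxy-5-methylbenzene 8 by lithiation between fluorine and methoxy (aryllithium 9). The formyl group goes in first. A carboxyl derivative next to the A1 methyl would divert a later metalation to the benzylic position.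

## Roads not taken

**Alternative 1:** Ring A is not bought as an arene but folded from an acyclic polyketide on ring B. The cuts are C11–O(B1) and the ring A bond A6–A1.

- Forward key step: heating dioxinone A2 with ring B phenol A3 releases an acylketene that acylates O(B1). Aldol condensation and dehydration of the resulting triketo ester give the depside A1.
- Merits: the ester is placed on O(B1) without any ambiguity, and ring A needs no separate building-block synthesis. The bromine on B6 of A1 allows an intramolecular copper-mediated ether closure, which is probably more reliable for this crowded ether than the intermolecular substitution of step 9.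
- Weak points: A1 still lacks the formyl group and the whole pyranone. Formylation must choose A4 over A2 between two free hydroxyls. The acylation at B3 must be done on a depsidone whose resorcinol ring A is the more nucleophilic arene. The aryl triketo ester can also cyclise with loss of the phenoxide.
- Comparison: this road is better for ester regiochemistry and for the ether closure. The chosen plan sets against it a fully substituted ring B in two steps from a commercial quinone and no electrophilic substitution on the assembled tricycle.

**Alternative 2:** The tricycle is made as a xanthone and one oxygen is inserted. The cut is O–B1 of the lactone, traced back to the C11–B1 bond of xanthone A5.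

- Forward key step: O-methylation of A5 to the 9-methoxyxanthylium ion and addition of H2O2 at C11, followed by a Criegee shift of B1 from carbon to oxygen, give the depsidone core A4.
- Merits: xanthones are made in one robust condensation, the diaryl ether is no problem at all, and the seven-membered ring appears in a single step. To the bare core this is shorter than the chosen plan.
- Weak points: the outcome depends on B1 migrating in preference to A6. Both are ortho-methyl, ortho-oxygen aryl groups, so the bias from the richer ring B is real but not secure. Electron-rich arenes and peroxide can also end in quinones. A4 lacks the formyl group and the pyranone, and O(B4) and O(B5) are both methyl ethers that must later be told apart.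
- Comparison: the chosen plan is longer to the tricycle. Against that it sets well-precedented reaction types in every step, the O(B4)/O(B5) distinction made at the outset, and all carbon substituents present before the rings are joined.

**Alternative 3:** Ring B is grown from a four-membered ring. The cut is B1–B2, with the diaryl ether already present.

- Forward key step: thermolysis of cyclobutenone A7 opens it to a dienylketene. 6π electrocyclisation and enolisation give the diaryl ether hydroquinone A6.
- Merits: the hindered ether is made by addition–elimination on a cyclobutenedione, which is easier than any arene–arene ether coupling. The ring B oxygens come out differentiated (isopropyl on O(B5), free O(B1) and O(B4)). On these two points this road is better than the chosen plan.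
- Weak points: B3 is still C–H in A6. The same acylation and oxa-Michael closure must therefore be run later, on a substrate that carries an acid-sensitive isopropyl ether and an activated anisole ring A. The formyl group is also missing and must be placed at A4 instead of A2. Making A7 takes several steps with site-selective additions to an unsymmetrical cyclobutenedione.
- Comparison: the chosen plan answers with the pyranone annulation done first on the simplest possible substrate and a ring A that arrives fully functionalised. Its price is the intermolecular ether formation of step 9.

Key step: step 2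

## Route

Step 1
Reactants: 1 2,3-dimethoxy-5-methyl-1,4-benzoquinone
Product: 2 2,3-dimethoxy-5-methylbenzene-1,4-diol
Conditions: Na2S2O4, EtOAc/H2O, rt, N2
Reagents that add atoms: none
Why: Dithionite reduction of a benzoquinone to its hydroquinone is a standard two-electron reduction; the product is kept under nitrogen and used at once because it re-oxidises in air.

Step 2
Reactants: 2 2,3-dimethoxy-5-methylbenzene-1,4-diol; 3 3-methylbut-2-enoic acid
Product: 5 6-hydroxy-7,8-dimethoxy-2,2,5-trimethylchroman-4-one, via aryl enone 4 (not isolated)
Conditions: P2O5/MeSO3H (1:10 w/w), 3 (1.1 equiv), 70 °C, N2; ice-water quench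
Reagents that add atoms: none
Why: P2O5 in MeSO3H turns 3 into its mixed anhydride or acylium ion, which acylates ring B either at O(B4) followed by an acid-mediated Fries shift or directly at B3, the position ortho to O(B4)H and para to the O(B6) methyl ether (Friedel–Crafts acylation, B3–C4 bond), to give enone 4. In 4 the protonated β,β-dimethyl enone is attacked at its tertiary β-carbon by O(B4)H (oxa-Michael addition, O1–C2 bond), which closes the pyranone in a 6-endo-trig mode. The closest known reaction type is the acid-mediated condensation of phenols with 3-methylbut-2-enoic acid to 2,2-dimethylchroman-4-ones, established for resorcinol- and hydroquinone-type phenols. No stereocentre arises because C2 bears two methyl groups. The step needs site selectivity on carbon and on oxygen, and the substrate supplies both: B3 is the only ring carbon with a hydrogen and O(B4) is the only hydroxyl ortho to it, while O(B1), shielded by methyl and methoxy neighbours, can at most be O-acylated, which changes nothing about where the ring forms. It also needs acylation to outrun conjugate alkylation at the β-carbon of the acid, which the dehydrating medium favours by holding the acid in its acylating form. The methyl ethers are stable to this non-oxidising acid, and nitrogen keeps the hydroquinone from returning to the quinone.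

Step 3
Reactants: 5 6-hydroxy-7,8-dimethoxy-2,2,5-trimethylchroman-4-one
Product: 6 7,8-dimethoxy-6-(methoxymethoxy)-2,2,5-trimethylchroman-4-one
Conditions: MOMCl, i-Pr2NEt, CH2Cl2, 0 °C → rt
Reagents that add atoms: chloromethyl methyl ether, COCCl
Why: O-alkylation of the only free hydroxyl (acetal protection of a phenol); the MOM group is chosen because it is inert to thiolate and carbonate and later leaves under the acid that cleaves the tert-butyl ester.

Step 4
Reactants: 6 7,8-dimethoxy-6-(methoxymethoxy)-2,2,5-trimethylchroman-4-one
Product: 7 7-hydroxy-8-methoxy-6-(methoxymethoxy)-2,2,5-trimethylchroman-4-one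
Conditions: NaSEt, DMF, 100 °C; aq. NH4Cl
Reagents that add atoms: none
Why: SN2 demethylation by ethanethiolate: the O(B6) aryloxide is the best leaving group because it is para to the C4 ketone (a vinylogous carboxylate), whereas the O(B5) ether is meta to it. Once the phenoxide has formed, the ring is deactivated toward a second cleavage, and the MOM acetal does not react with thiolate.

Step 5
Reactants: 8 1-fluoro-3-methoxy-5-methylbenzene
Product: 10 2-fluoro-6-methoxy-4-methylbenzaldehyde, via aryllithium 9 (not isolated)
Conditions: n-BuLi, THF, −78 °C; DMF, −78 °C → rt; aq. HCl
Reagents that add atoms: N,N-dimethylformamide, CN(C)C=O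
Why: Directed ortho-metalation: the hydrogen between fluorine and methoxy is the most acidic and is flanked by two coordinating groups, so lithiation occurs there and DMF formylates aryllithium 9; −78 °C prevents loss of LiF to an aryne.

Step 6
Reactants: 10 2-fluoro-6-methoxy-4-methylbenzaldehyde
Product: 11 3-bromo-2-fluoro-6-methoxy-4-methylbenzaldehyde
Conditions: NBS, DMF, rt → 40 °C, dark
Reagents that add atoms: N-bromosuccinimide, O=C1CCC(=O)N1Br
Why: Electrophilic aromatic bromination at the free position para to the methoxy group and meta to the formyl group, as in the bromination of 2-methoxybenzaldehydes; polar conditions in the dark avoid benzylic bromination.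

Step 7
Reactants: 11 3-bromo-2-fluoro-6-methoxy-4-methylbenzaldehyde
Product: 12 2-fluoro-3-formyl-4-methoxy-6-methylbenzoic acid
Conditions: Pd(OAc)2 (5 mol%), Xantphos, CO (1 atm), Et3N, H2O, DMF, 80 °C; aq. HCl
Reagents that add atoms: carbon monoxide, [C-]#[O+]; water, O
Why: Palladium-catalysed hydroxycarbonylation of an aryl bromide: zerovalent palladium inserts into the C–Br bond, CO insertion gives the acylpalladium species and water cleaves it to the acid. The aldehyde is tolerated and the mild amine base leaves the activated C–F bond alone.

Step 8
Reactants: 12 2-fluoro-3-formyl-4-methoxy-6-methylbenzoic acid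
Product: 13 tert-butyl 2-fluoro-3-formyl-4-methoxy-6-methylbenzoate
Conditions: tert-butyl 2,2,2-trichloroacetimidate, cyclohexane/CH2Cl2, rt
Reagents that add atoms: tert-butyl 2,2,2-trichloroacetimidate, CC(C)(C)OC(=N)C(Cl)(Cl)Cl
Why: Esterification by alkyl transfer: the acid protonates the imidate and the carboxylate captures the tert-butyl cation, so the two ortho substituents that would block acyl substitution do not matter. The tert-butyl ester can later be removed by acid, without hydroxide.

Step 9
Reactants: 7 7-hydroxy-8-methoxy-6-(methoxymethoxy)-2,2,5-trimethylchroman-4-one; 13 tert-butyl 2-fluoro-3-formyl-4-methoxy-6-methylbenzoate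
Product: 14 tert-butyl 3-formyl-4-methoxy-2-{[8-methoxy-6-(methoxymethoxy)-2,2,5-trimethyl-4-oxochroman-7-yl]oxy}-6-methylbenzoate
Conditions: Cs2CO3, DMF, 70 °C
Reagents that add atoms: none
Why: Nucleophilic aromatic substitution by addition–elimination: the cesium phenoxide of 7, the only free hydroxyl, adds at A5 of 13, where fluorine is flanked by formyl and ester groups that stabilise the Meisenheimer intermediate and the methoxy and methyl donors sit meta. The tert-butyl ester, the MOM ether and the pyranone are stable to carbonate at this temperature.

Step 10
Reactants: 14 tert-butyl 3-formyl-4-methoxy-2-{[8-methoxy-6-(methoxymethoxy)-2,2,5-trimethyl-4-oxochroman-7-yl]oxy}-6-methylbenzoate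
Product: 16 the depsidone bearing methyl ethers on O(A3) and O(B5) (target skeleton with A3-OMe, A4-CHO, B5-OMe), via seco hydroxy acid 15 (not isolated)
Conditions: TFA/CH2Cl2 (1:3), H2O (2 equiv), rt; evaporate, toluene azeotrope; TFAA, toluene, 0 °C → rt
Reagents that add atoms: none
Why: Acidolysis by alkyl–oxygen fission removes the tert-butyl ester and the MOM acetal together to give hydroxy acid 15. TFAA then forms the mixed anhydride of the hindered acid, which O(B1)H captures intramolecularly (anhydride-mediated depsidone lactonisation). O(B5) is still a methyl ether, so only one lactone can form, and no base is present that could move the aryl group from O(B6) to O(B1).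

Step 11
Reactants: 16 the depsidone bearing methyl ethers on O(A3) and O(B5)
Product: 17 CNP0271978.0 (depsidone with A1-CH3, A3-OH, A4-CHO, B2-CH3, B5-OH and the 2,2-dimethylpyran-4-one fused at B3/B4)
Conditions: BBr3, CH2Cl2, −78 → 0 °C; H2O
Reagents that add atoms: none
Why: Lewis-acid cleavage of aryl methyl ethers: BBr3 coordinates each methoxy oxygen and bromide removes the methyl group, helped at O(A3) by chelation to the formyl oxygen and at O(B5) by its two oxygen neighbours. The aryl ester and the diaryl ether are not expected to cleave at or below 0 °C.

## Compound list

1 | 2,3-dimethoxy-5-methyl-1,4-benzoquinone | COC1=C(OC)C(=O)C(C)=CC1=O | starting material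
2 | 2,3-dimethoxy-5-methylbenzene-1,4-diol | COc1c(O)cc(C)c(O)c1OC | intermediate
3 | 3-methylbut-2-enoic acid | CC(C)=CC(=O)O | starting material
4 | 1-(2,5-dihydroxy-3,4-dimethoxy-6-methylphenyl)-3-methylbut-2-en-1-one | COc1c(OC)c(O)c(C(=O)C=C(C)C)c(C)c1O | intermediate (not isolated)
5 | 6-hydroxy-7,8-dimethoxy-2,2,5-trimethylchroman-4-one | COc1c(OC)c2OC(C)(C)CC(=O)c2c(C)c1O | intermediate
6 | 7,8-dimethoxy-6-(methoxymethoxy)-2,2,5-trimethylchroman-4-one | COCOc1c(C)c2C(=O)CC(C)(C)Oc2c(OC)c1OC | intermediate
7 | 7-hydroxy-8-methoxy-6-(methoxymethoxy)-2,2,5-trimethylchroman-4-one | COCOc1c(C)c2C(=O)CC(C)(C)Oc2c(OC)c1O | intermediate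
8 | 1-fluoro-3-methoxy-5-methylbenzene | COc1cc(C)cc(F)c1 | starting material
9 | (2-fluoro-6-methoxy-4-methylphenyl)lithium | [Li]c1c(F)cc(C)cc1OC | intermediate (not isolated)
10 | 2-fluoro-6-methoxy-4-methylbenzaldehyde | COc1cc(C)cc(F)c1C=O | intermediate
11 | 3-bromo-2-fluoro-6-methoxy-4-methylbenzaldehyde | COc1cc(C)c(Br)c(F)c1C=O | intermediate
12 | 2-fluoro-3-formyl-4-methoxy-6-methylbenzoic acid | COc1cc(C)c(C(=O)O)c(F)c1C=O | intermediate
13 | tert-butyl 2-fluoro-3-formyl-4-methoxy-6-methylbenzoate | COc1cc(C)c(C(=O)OC(C)(C)C)c(F)c1C=O | intermediate
14 | tert-butyl 3-formyl-4-methoxy-2-{[8-methoxy-6-(methoxymethoxy)-2,2,5-trimethyl-4-oxochroman-7-yl]oxy}-6-methylbenzoate | COc1cc(C)c(C(=O)OC(C)(C)C)c(Oc2c(OC)c3OC(C)(C)CC(=O)c3c(C)c2OCOC)c1C=O | intermediate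
15 | 3-formyl-2-[(6-hydroxy-8-methoxy-2,2,5-trimethyl-4-oxochroman-7-yl)oxy]-4-methoxy-6-methylbenzoic acid | COc1cc(C)c(C(=O)O)c(Oc2c(OC)c3OC(C)(C)CC(=O)c3c(C)c2O)c1C=O | intermediate (not isolated)
16 | depsidone with methyl ethers on O(A3) and O(B5): the target skeleton with A3-OMe and B5-OMe | Cc1cc(OC)c(C=O)c2c1C(=O)Oc1c(C)c3c(c(OC)c1O2)OC(C)(C)CC3=O | intermediate
17 | CNP0271978.0 | Cc1cc(O)c(C=O)c2c1C(=O)Oc1c(C)c3c(c(O)c1O2)OC(C)(C)CC3=O | target

## Step count and risks

Total: 11 steps. Longest linear sequence: 7 steps (1, 2, 3, 4, 9, 10, 11). The ring A branch (steps 5 to 8) joins at step 9 and is equally long.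

**Step 2 (key step).**
- Risk: alkylation of B3 by the β-carbon of the protonated acid, followed by lactonisation onto O(B4), may compete with acylation. This is the path hydroquinones take in sulfonic acid without a dehydrating agent. B3 also lies between a hydroxyl and a methyl group, so slow C-acylation could let O-acylation at O(B1) and re-oxidation take over. Any ester formed at O(B1) can be cleaved by brief methanolysis.
- Fallback: set out from 2. Friedel–Crafts acetylation at the same carbon with AcOH/BF3·OEt2 at 90 °C should give 1-(2,5-dihydroxy-3,4-dimethoxy-6-methylphenyl)ethan-1-one F1. Kabbe condensation with acetone and pyrrolidine (enamine aldol, dehydration, oxa-Michael closure by O(B4)) returns to the route at 5. The pyranone is then assembled from a two-carbon and a three-carbon unit, so conjugate alkylation cannot occur.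

**Step 9.**
- Risk: addition at A5 may be slow because the carbon is flanked by the formyl group and a bulky, twisted tert-butyl ester and the nucleophile is a weakly nucleophilic para-acyl phenoxide. Carbonate-mediated aldol condensation between the C3 methylene and the aldehyde can then compete.
- Fallback: set out from 7 and use the less encumbered fluoride 11, whose fluorine is activated by the ortho formyl group and the ortho bromine. Cs2CO3 in DMF should give 3-bromo-6-methoxy-2-{[8-methoxy-6-(methoxymethoxy)-2,2,5-trimethyl-4-oxochroman-7-yl]oxy}-4-methylbenzaldehyde F2. TFA in CH2Cl2 then gives 3-bromo-2-[(6-hydroxy-8-methoxy-2,2,5-trimethyl-4-oxochroman-7-yl)oxy]-6-methoxy-4-methylbenzaldehyde F3. Palladium-catalysed carbonylative lactonisation (Pd(OAc)2, Xantphos, CO, Et3N, toluene, 100 °C) introduces C11 after the ether bond and is captured by O(B1)H. It returns to the route at 16 and makes steps 7 and 8 unnecessary.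

**Step 4.**
- Risk: the selectivity between the two methyl ethers may erode, or thiolate-induced enolisation may open the pyranone by β-elimination of the B4 phenoxide with thiol addition to the enone.
- Fallback: set out from 5 and use its free O(B1)H as a directing group. BCl3 in CH2Cl2 (−78 → 0 °C) forms the aryloxyboron chloride, which delivers cleavage to the neighbouring O(B6) methyl and should stop at the cyclic borate, giving 6,7-dihydroxy-8-methoxy-2,2,5-trimethylchroman-4-one F4. Its more acidic hydroxyl, O(B6)H para to the ketone, is then arylated with 13 using one equivalent of KHCO3 in DMF. The limited base is meant to avoid a phenoxide on O(B1) and hence aryl migration. This gives tert-butyl 3-formyl-2-[(6-hydroxy-8-methoxy-2,2,5-trimethyl-4-oxochroman-7-yl)oxy]-4-methoxy-6-methylbenzoate F5. TFA converts F5 into 15, where the route is rejoined for the TFAA closure of step 10.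

**Step 11.**
- Risk: the tertiary C2–O1 bond of the pyranone may ionise under excess Lewis acid (ring opening to the β-bromo ketone or enone) before the shielded O(B5) methyl is fully cleaved. Prolonged exposure could also cleave the lactone.
- Fallback: set out from 16 and accept the opening. BBr3 is run to complete ether cleavage at rt, and work-up with loss of HBr should give the ring-opened 2-hydroxyaryl 3-methylbut-2-enoyl ketone F6 (the depsidone with B3–C(=O)CH=C(CH3)2 and free O(B4)H, O(B5)H and O(A3)H). TsOH in toluene at 60 °C then re-closes the pyranone by oxa-Michael addition of O(B4)H, the only hydroxyl ortho to the acyl group, and arrives at 17.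

**Step 6.**
- Risk: substitution ortho to the methoxy group (para to fluorine) may compete, and the formyl-deactivated ring may react slowly enough for benzylic bromination to appear.
- Fallback: set out from 8 and invert the order. NBS in MeCN brominates the more reactive anisole para to the methoxy group to give 2-bromo-1-fluoro-5-methoxy-3-methylbenzene F7. LiN(i-Pr)2 in THF at −78 °C then removes the proton between fluorine and methoxy without bromine–lithium exchange, and DMF gives 11, where the route is rejoined.

## Further compounds

F1 | step 2 | 1-(2,5-dihydroxy-3,4-dimethoxy-6-methylphenyl)ethan-1-one | CC(=O)c1c(C)c(O)c(OC)c(OC)c1O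
F2 | step 9 | 3-bromo-6-methoxy-2-{[8-methoxy-6-(methoxymethoxy)-2,2,5-trimethyl-4-oxochroman-7-yl]oxy}-4-methylbenzaldehyde | COc1cc(C)c(Br)c(Oc2c(OC)c3OC(C)(C)CC(=O)c3c(C)c2OCOC)c1C=O
F3 | step 9 | 3-bromo-2-[(6-hydroxy-8-methoxy-2,2,5-trimethyl-4-oxochroman-7-yl)oxy]-6-methoxy-4-methylbenzaldehyde | COc1cc(C)c(Br)c(Oc2c(OC)c3OC(C)(C)CC(=O)c3c(C)c2O)c1C=O
F4 | step 4 | 6,7-dihydroxy-8-methoxy-2,2,5-trimethylchroman-4-one | COc1c(O)c(O)c(C)c2C(=O)CC(C)(C)Oc12
F5 | step 4 | tert-butyl 3-formyl-2-[(6-hydroxy-8-methoxy-2,2,5-trimethyl-4-oxochroman-7-yl)oxy]-4-methoxy-6-methylbenzoate | COc1cc(C)c(C(=O)OC(C)(C)C)c(Oc2c(OC)c3OC(C)(C)CC(=O)c3c(C)c2O)c1C=O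
F6 | step 11 | ring-opened enone of the target: depsidone with B3–C(=O)CH=C(CH3)2 and free hydroxyls on B4, B5 and A3 | Cc1cc(O)c(C=O)c2c1C(=O)Oc1c(C)c(C(=O)C=C(C)C)c(O)c(O)c1O2
F7 | step 6 | 2-bromo-1-fluoro-5-methoxy-3-methylbenzene | COc1cc(C)c(Br)c(F)c1
A1 | alternative 1 | 3,4-bis(benzyloxy)-2-bromo-6-methylphenyl 2,4-dihydroxy-6-methylbenzoate | Cc1cc(O)cc(O)c1C(=O)Oc1c(C)cc(OCc2ccccc2)c(OCc2ccccc2)c1Br
A2 | alternative 1 | 6-(2,4-dioxopentyl)-2,2-dimethyl-4H-1,3-dioxin-4-one | CC(=O)CC(=O)CC1=CC(=O)OC(C)(C)O1
A3 | alternative 1 | 3,4-bis(benzyloxy)-2-bromo-6-methylphenol | Cc1cc(OCc2ccccc2)c(OCc2ccccc2)c(Br)c1O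
A4 | alternative 2 | 6,7-dimethoxy-1,9-dimethyl-11-oxo-11H-dibenzo[b,e][1,4]dioxepin-3-yl acetate | CC(=O)Oc1cc(C)c2c(c1)Oc1c(OC)c(OC)cc(C)c1OC2=O
A5 | alternative 2 | 5,6-dimethoxy-1,8-dimethyl-9-oxo-9H-xanthen-3-yl acetate | CC(=O)Oc1cc(C)c2c(c1)Oc1c(OC)c(OC)cc(C)c1C2=O
A6 | alternative 3 | methyl 2-(3,6-dihydroxy-2-isopropoxy-5-methylphenoxy)-4-methoxy-6-methylbenzoate | COC(=O)c1c(C)cc(OC)cc1Oc1c(O)c(C)cc(O)c1OC(C)C
A7 | alternative 3 | methyl 2-{[3-hydroxy-2-isopropoxy-4-oxo-3-((E)-prop-1-en-1-yl)cyclobut-1-en-1-yl]oxy}-4-methoxy-6-methylbenzoate (racemic) | COC(=O)c1c(C)cc(OC)cc1OC1=C(OC(C)C)C(O)(/C=C/C)C1=O
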